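## Retrosynthetic overview

- **Feature:** ring A (the cyclohexane carrying the acrylic acid) and the δ-lactone are fused through the C4a'–C8a' bond. These are the CH on the spiro carbon and the CH on the lactone C=O, so the lactone O–C(=O) unit can tether a [4+2] addition that builds both rings at once.
- **Endgame:** acrylic acid ⇐ isopropenyl ⇐ equatorial acetyl ⇐ (epimerisation) axial acetyl ⇐ dioxolane on the saturated cycloadduct.
- **Key disconnection:** cyclohexene + δ-lactone ⇐ (E,E)-dienyl and acryloyloxymethyl groups, both on C2 of an 8,8-dimethyl-6-oxabicyclo[3.2.1]octan-3-one.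
- **Precursor:** quaternary C2 ⇐ tethered C-acylation of an extended enolate of the monocyclic enone, where C6 is the only nucleophilic carbon and the tether fixes the face. Side chain ⇐ aldol condensation. First stereocentre ⇐ Rh-catalysed vinylation of 4,4-dimethylcyclohexadienone.
- **Ring order:** carbocycle (bought) → temporary γ-lactone → tetrahydrofuran bridge → ring A and δ-lactone together.

Key step: step 14

**Locants:**
- Oxabicycle: C1 (bridgehead bearing C7H2), C2 (quaternary/spiro), C3 (C=O), C4, C5 (bridgehead CH–O), O6, C7, C8 (CMe2).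
- Lactone/ring A part, primed: C1' (lactone C=O), O2', C3'H2, C4' = C2, C4a', C5'–C8', C8a'.
- Ca–Cd are the four diene carbons counted from C2.

**Assumption:** the facial sense of vinyl transfer from the rhodium/(R)-BINAP catalyst to 4,4-dimethylcyclohexa-2,5-dienone is taken to be the one known for 2-cyclohexenone, which leads to the (R)-adduct. Were it opposite, (S)-BINAP would be used and nothing else changes.

## Route

Step 1
Reactants: 1 4,4-dimethylcyclohex-2-en-1-one
Product: 2 4,4-dimethylcyclohexa-2,5-dien-1-one
Conditions: DDQ, 1,4-dioxane, reflux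
Reagents that add atoms: none
Why: DDQ dehydrogenation of an enone through its dienol is a standard way to cross-conjugated cyclohexadienones, the quaternary C4 rules out aromatisation, and no stereocentre is formed.

Step 2
Reactants: 2 4,4-dimethylcyclohexa-2,5-dien-1-one
Product: 3 (R)-4,4-dimethyl-5-vinylcyclohex-2-en-1-one
Conditions: CH2=CHBF3K (1.2 equiv), [Rh(cod)Cl]2 (2.5 mol %), (R)-BINAP (6 mol %), Et3N, toluene/H2O, 80 °C
Reagents that add atoms: potassium vinyltrifluoroborate, C=C[B-](F)(F)F.[K+]
Why: The Hayashi–Miyaura asymmetric 1,4-addition desymmetrises the two homotopic enone arms, the BINAP-bound vinylrhodium species choosing one β-carbon face and so setting C5 as R (future C1), while the adduct is more hindered than 2 and should resist a second addition.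

Step 3
Reactants: 3 (R)-4,4-dimethyl-5-vinylcyclohex-2-en-1-one
Product: 5 (S)-5-(hydroxymethyl)-4,4-dimethylcyclohex-2-en-1-one, via keto aldehyde 4 (not isolated)
Conditions: O3 (titrated), CH2Cl2/MeOH, −78 °C; Me2S, −78 °C to rt; then NaBH4, −78 °C
Reagents that add atoms: ozone, [O-][O+]=O
Why: Ozonolysis takes the electron-neutral vinyl group well before the electron-poor neopentyl enone C=C, and NaBH4 at −78 °C reduces the aldehyde in preference to the conjugated ketone, so the vinyl group is cut back to the future C7 without touching the stereocentre (the descriptor changes only through CIP priorities).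

Step 4
Reactants: 5 (S)-5-(hydroxymethyl)-4,4-dimethylcyclohex-2-en-1-one
Product: 6 (S)-5-[(tert-butyldimethylsilyloxy)methyl]-4,4-dimethylcyclohex-2-en-1-one
Conditions: TBSCl, imidazole, CH2Cl2, 0 °C to rt
Reagents that add atoms: tert-butyldimethylsilyl chloride, CC(C)(C)[Si](C)(C)Cl
Why: Standard silylation of a primary alcohol under weakly basic conditions keeps the ring open as the enone and removes the OH proton before the enolate chemistry of step 7.

Step 5
Reactants: 7 ethyl 2-(2-methyl-1,3-dioxolan-2-yl)acetate
Product: 8 2-(2-methyl-1,3-dioxolan-2-yl)acetaldehyde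
Conditions: i-Bu2AlH (1.05 equiv), CH2Cl2, −78 °C; aq potassium sodium tartrate
Reagents that add atoms: none
Why: Partial reduction of an ester stops at the tetrahedral aluminium hemiacetal at −78 °C and releases the aldehyde only on work-up, and the ketal is inert.

Step 6
Reactants: 8 2-(2-methyl-1,3-dioxolan-2-yl)acetaldehyde
Product: 9 (E)-4-(2-methyl-1,3-dioxolan-2-yl)but-2-enal
Conditions: Ph3P=CHCHO, CH2Cl2, rt
Reagents that add atoms: (triphenylphosphoranylidene)acetaldehyde, O=CC=P(c1ccccc1)(c1ccccc1)c1ccccc1
Why: The Wittig reaction of a stabilised ylide gives the (E)-enal, and one equivalent of ylide limits further homologation.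

Step 7
Reactants: 6 (S)-5-[(tert-butyldimethylsilyloxy)methyl]-4,4-dimethylcyclohex-2-en-1-one; 9 (E)-4-(2-methyl-1,3-dioxolan-2-yl)but-2-enal
Product: 10 (5S)-5-[(tert-butyldimethylsilyloxy)methyl]-6-[(E)-1-hydroxy-4-(2-methyl-1,3-dioxolan-2-yl)but-2-en-1-yl]-4,4-dimethylcyclohex-2-en-1-one (epimers at C6 and at the carbinol carbon)
Conditions: LiN(i-Pr)2, THF, −78 °C; 9; AcOH, −78 °C
Reagents that add atoms: none
Why: C4 is quaternary, so C6 is the only enolisable carbon of 6 and a single cross-conjugated lithium dienolate adds 1,2 to the enal (directed aldol addition), a regiocontrol the closed oxabicyclic ketone would not offer because its other α-CH2 lies next to the C–O bond and would β-eliminate; the two new centres are erased in steps 8 and 10.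

Step 8
Reactants: 10 aldol adduct
Product: 12 (5R,6E)-5-[(tert-butyldimethylsilyloxy)methyl]-4,4-dimethyl-6-[(E)-4-(2-methyl-1,3-dioxolan-2-yl)but-2-en-1-ylidene]cyclohex-2-en-1-one, via mesylate 11 (not isolated)
Conditions: MsCl, Et3N, CH2Cl2, 0 °C; then DBU (1.1 equiv), 0 °C to rt
Reagents that add atoms: none
Why: Mesylation and E1cB loss of methanesulfonate across C6–H give the cross-conjugated alkylidene enone as its thermodynamic isomer, and alkene position and geometry are not critical because every isomer feeds the same extended enolate in step 10.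

Step 9
Reactants: 12 silyl ether
Product: 13 (5R,6E)-5-(hydroxymethyl)-4,4-dimethyl-6-[(E)-4-(2-methyl-1,3-dioxolan-2-yl)but-2-en-1-ylidene]cyclohex-2-en-1-one
Conditions: HF·pyridine, pyridine, THF, 0 °C to rt
Reagents that add atoms: none
Why: Fluoride-driven Si–O cleavage under pyridine-buffered, non-basic conditions frees the primary alcohol without starting the oxa-Michael closure, and the dioxolane, not allylic at this stage, should survive.

Step 10
Reactants: 13 hydroxymethyl trienone
Product: 15 (3aR,7aR)-4,4-dimethyl-7a-[(1E,3E)-4-(2-methyl-1,3-dioxolan-2-yl)buta-1,3-dien-1-yl]-3a,4-dihydro-2-benzofuran-1,7(3H,7aH)-dione (cis-fused), via imidazolide 14 (not isolated)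
Conditions: CDI, CH2Cl2, rt, aqueous wash; LiN(SiMe3)2, THF, −78 to −30 °C; AcOH
Reagents that add atoms: 1,1'-carbonyldiimidazole, O=C(n1ccnc1)n1ccnc1
Why: The side-chain CH2 next to the dioxolane carries the only acidic C–H of 14, so one extended enolate forms and its α-carbon (C6) attacks the tethered acyl imidazole in a Dieckmann-type five-membered-ring C-acylation; the three-atom tether reaches only the face of C6 that carries the CH2O arm, so the lactone carbonyl (future C3') ends cis to that arm and the side chain trans to it, while the double bonds move out of conjugation into the (1E,3E)-diene through the s-trans, allylic-strain-free conformer.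

Step 11
Reactants: 15 β-keto lactone
Product: 16 (5R,6S)-5,6-bis(hydroxymethyl)-4,4-dimethyl-6-[(1E,3E)-4-(2-methyl-1,3-dioxolan-2-yl)buta-1,3-dien-1-yl]cyclohex-2-en-1-ol (C1 epimers)
Conditions: i-Bu2AlH (excess), CH2Cl2, −78 to 0 °C; aq potassium sodium tartrate
Reagents that add atoms: none
Why: The hydride reduces the enone carbonyl 1,2 and the γ-lactone through its lactol to the diol, hydride transfer at low temperature being faster than retro-Claisen cleavage of the non-enolisable β-keto lactone, and the new carbinol centre is of no consequence because it is re-oxidised.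

Step 12
Reactants: 16 triol
Product: 18 (1R,2S,5R)-2-(hydroxymethyl)-8,8-dimethyl-2-[(1E,3E)-4-(2-methyl-1,3-dioxolan-2-yl)buta-1,3-dien-1-yl]-6-oxabicyclo[3.2.1]octan-3-one, via open enone diol 17 (not isolated)
Conditions: MnO2 (excess), CH2Cl2, rt
Reagents that add atoms: none
Why: MnO2 oxidises only the allylic secondary alcohol, and the CH2OH on the tertiary ring carbon, pressed against the gem-dimethyl carbon, then adds to the regenerated enone in a five-membered-ring oxa-Michael closure (tandem allylic oxidation/oxa-Michael) from its own face, which sets C5 as R; no soluble base is added because an alkoxide on the C2 CH2OH could expel formaldehyde, and closure by that hydroxyl to a 2-oxabicyclo[2.2.2]octane would eclipse the fully substituted ring bond.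

Step 13
Reactants: 18 hydroxymethyl oxabicyclic ketone; 19 acryloyl chloride
Product: 20 [(1R,2S,5R)-8,8-dimethyl-2-[(1E,3E)-4-(2-methyl-1,3-dioxolan-2-yl)buta-1,3-dien-1-yl]-3-oxo-6-oxabicyclo[3.2.1]octan-2-yl]methyl acrylate
Conditions: 19, Et3N, DMAP (cat.), CH2Cl2, −20 °C
Reagents that add atoms: none
Why: O-acylation of the neopentyl primary alcohol with an acid chloride is fast at low temperature, where a tertiary amine is too weak to start retro-aldol or retro-oxa-Michael processes.

Step 14
Reactants: 20 dienyl acrylate
Product: 21 (1R,2S,4a'R,5R,7'R,8a'S)-8,8-dimethyl-7'-(2-methyl-1,3-dioxolan-2-yl)-4a',7',8',8a'-tetrahydrospiro[6-oxabicyclo[3.2.1]octane-2,4'-isochromene]-1',3(3'H)-dione (cis-fused; C2, lactone C=O and dioxolanyl carbon all on one face of the cyclohexene)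
Conditions: BHT (0.1 equiv), toluene (5 mM), sealed tube, 150 °C
Reagents that add atoms: none
Why: This is a concerted, suprafacial thermal [4+2] addition, the ester-tethered intramolecular Diels–Alder reaction known for hexadienyl acrylates, in which the acrylate α-carbon bonds to Ca and the acrylate CH2 to Cd. The cyclohexene is the ring of the cycloaddition itself and the δ-lactone closes in the fused mode through the four-atom tether C2–CH2–O–C(=O), the bridged mode being out of reach for so short a tether, and the quaternary C2 compresses the reacting ends, which repays part of the cost of turning the ester into its lactone-like s-cis form. The planar ester enforces a boat-like tether with its carbonyl endo under Cb–Cc, which makes H-4a' and H-8a' cis (8a'S), whereas the exo mode would push the ester under the bridgehead flank of C2. The diene face, and so C4a' (R) relative to C2, follows from the rotamer about C2–Ca in which the CH2O arm stands perpendicular to the diene, the flat C3 carbonyl lies beside Cb–H where allylic strain is smallest, and the bulky C1 bridgehead with the C8 methyl groups sits beside the small Ca–H. Suprafacial addition to the (E,E)-diene puts the dioxolanyl carbon on C7' cis to C2, the wrong relationship, which is repaired at the ketone stage in step 16. The step needs endo and facial selectivity and survival of the dienylic ketal, hence no Lewis acid, and BHT with high dilution holds back acrylate polymerisation and intermolecular addition.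

Step 15
Reactants: 21 cyclohexene lactone
Product: 22 (1R,2S,4a'R,5R,7'S,8a'S)-8,8-dimethyl-7'-(2-methyl-1,3-dioxolan-2-yl)hexahydrospiro[6-oxabicyclo[3.2.1]octane-2,4'-isochromane]-1',3-dione
Conditions: H2 (1 atm), Pd/C, EtOAc, rt
Reagents that add atoms: none
Why: Heterogeneous hydrogenation saturates the only C=C, creates no stereocentre (the C7' descriptor changes through CIP priorities only) and leaves ketone, lactone and ketal alone.

Step 16
Reactants: 22 saturated ketal lactone
Product: 24 (1R,2S,4a'R,5R,7'R,8a'S)-7'-acetyl-8,8-dimethylhexahydrospiro[6-oxabicyclo[3.2.1]octane-2,4'-isochromane]-1',3-dione (acetyl equatorial and trans to C2), via axial methyl ketone 23 (not isolated)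
Conditions: 1 M HCl, THF, rt; then DBU (0.3 equiv), CH2Cl2, rt
Reagents that add atoms: water, O
Why: Acid hydrolysis of the dioxolane unmasks a methyl ketone whose acetyl group is axial and 1,3-diaxial to the lactone carbonyl, so base-mediated epimerisation through the ketone enolate runs strongly downhill to the equatorial 7'R isomer, while the less acidic lactone α-H at C8a' is left alone and any opening of the ether bridge is reversible.

Step 17
Reactants: 24 equatorial methyl ketone
Product: 25 (1R,2S,4a'R,5R,7'R,8a'S)-8,8-dimethyl-7'-(prop-1-en-2-yl)hexahydrospiro[6-oxabicyclo[3.2.1]octane-2,4'-isochromane]-1',3-dione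
Conditions: Ph3PCH3Br (1.5 equiv), KOt-Bu (1.4 equiv), THF, 0 °C; then 24, −78 to 0 °C
Reagents that add atoms: methyltriphenylphosphonium bromide, C[P+](c1ccccc1)(c1ccccc1)c1ccccc1.[Br-]
Why: The Wittig methylenation picks the open methyl ketone over the lactone and over the C3 ketone, which is flanked by the spiro carbon and screened by the C8 methyl on one face and the O6–C7 bridge on the other, and it avoids strong-base enolisation, which would also strike C4–H2 of the ring ketone and open the ether bridge.

Step 18
Reactants: 25 isopropenyl compound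
Product: 27 2-[(1R,2S,4a'R,5R,7'R,8a'S)-8,8-dimethyl-1',3-dioxohexahydrospiro[6-oxabicyclo[3.2.1]octane-2,4'-isochromane]-7'-yl]acrylaldehyde, via allylic alcohol 26 (not isolated)
Conditions: SeO2 (0.3 equiv), t-BuOOH, CH2Cl2, 0 °C to rt; then MnO2, CH2Cl2, rt
Reagents that add atoms: selenium dioxide, O=[Se]=O; tert-butyl hydroperoxide, CC(C)(C)OO (terminal oxidant that restores SeO2)
Why: The SeO2 allylic oxidation (ene reaction, then [2,3]-sigmatropic shift) of an isopropenyl group on a ring is the usual terpenoid entry to the 2-substituted allyl alcohol, room temperature spares the ketone α-CH2, and MnO2 brings alcohol and any enal already present to a single enal.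

Step 19
Reactants: 27 enal
Product: 28 2-[(1R,2S,4a'R,5R,7'R,8a'S)-8,8-dimethyl-1',3-dioxohexahydrospiro[6-oxabicyclo[3.2.1]octane-2,4'-isochromane]-7'-yl]acrylic acid (target)
Conditions: NaClO2, NaH2PO4, 2-methyl-2-butene, t-BuOH/H2O, rt
Reagents that add atoms: sodium chlorite, [Na+].[O-]Cl=O
Why: The Pinnick oxidation turns the enal into the acid at mildly acidic pH, so no saponification is needed, the lactone stays closed and a retro-aldol-prone β-hydroxy ketone is never exposed.

## Compound list

1 | 4,4-dimethylcyclohex-2-en-1-one | CC1(C)CCC(=O)C=C1 | starting material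
2 | 4,4-dimethylcyclohexa-2,5-dien-1-one | CC1(C)C=CC(=O)C=C1 | intermediate
3 | (R)-4,4-dimethyl-5-vinylcyclohex-2-en-1-one | C=C[C@H]1CC(=O)C=CC1(C)C | intermediate
4 | (S)-2,2-dimethyl-5-oxocyclohex-3-ene-1-carbaldehyde | O=C[C@H]1CC(=O)C=CC1(C)C | intermediate
5 | (S)-5-(hydroxymethyl)-4,4-dimethylcyclohex-2-en-1-one | OC[C@H]1CC(=O)C=CC1(C)C | intermediate
6 | (S)-5-[(tert-butyldimethylsilyloxy)methyl]-4,4-dimethylcyclohex-2-en-1-one | CC(C)(C)[Si](C)(C)OC[C@H]1CC(=O)C=CC1(C)C | intermediate
7 | ethyl 2-(2-methyl-1,3-dioxolan-2-yl)acetate | CCOC(=O)CC1(C)OCCO1 | starting material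
8 | 2-(2-methyl-1,3-dioxolan-2-yl)acetaldehyde | O=CCC1(C)OCCO1 | intermediate
9 | (E)-4-(2-methyl-1,3-dioxolan-2-yl)but-2-enal | O=C/C=C/CC1(C)OCCO1 | intermediate
10 | aldol adduct, (5S), epimers at C6 and carbinol carbon | CC(C)(C)[Si](C)(C)OC[C@H]1C(C(O)/C=C/CC2(C)OCCO2)C(=O)C=CC1(C)C | intermediate
11 | methanesulfonate of 10 | CC(C)(C)[Si](C)(C)OC[C@H]1C(C(OS(C)(=O)=O)/C=C/CC2(C)OCCO2)C(=O)C=CC1(C)C | intermediate
12 | (5R,6E)-silyloxymethyl alkylidene enone | CC(C)(C)[Si](C)(C)OC[C@H]1/C(=C\C=C\CC2(C)OCCO2)C(=O)C=CC1(C)C | intermediate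
13 | (5R,6E)-hydroxymethyl alkylidene enone | OC[C@H]1/C(=C\C=C\CC2(C)OCCO2)C(=O)C=CC1(C)C | intermediate
14 | imidazole-1-carboxylate of 13 | O=C(OC[C@H]1/C(=C\C=C\CC2(C)OCCO2)C(=O)C=CC1(C)C)n1ccnc1 | intermediate
15 | (3aR,7aR) cis-fused dienyl β-keto γ-lactone | O=C1OC[C@@H]2C(C)(C)C=CC(=O)[C@]12/C=C/C=C/C3(C)OCCO3 | intermediate
16 | (5R,6S)-triol, C1 epimers | OC[C@@H]1C(C)(C)C=CC(O)[C@@]1(CO)/C=C/C=C/C2(C)OCCO2 | intermediate
17 | (5R,6S)-5,6-bis(hydroxymethyl) dienyl enone | OC[C@@H]1C(C)(C)C=CC(=O)[C@@]1(CO)/C=C/C=C/C2(C)OCCO2 | intermediate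
18 | (1R,2S,5R)-2-hydroxymethyl-2-dienyl oxabicyclic ketone | OC[C@@]1(/C=C/C=C/C2(C)OCCO2)C(=O)C[C@H]2OC[C@@H]1C2(C)C | intermediate
19 | acryloyl chloride | C=CC(=O)Cl | starting material
20 | dienyl acrylate on the oxabicyclic ketone (key-step precursor) | C=CC(=O)OC[C@@]1(/C=C/C=C/C2(C)OCCO2)C(=O)C[C@H]2OC[C@@H]1C2(C)C | intermediate
21 | cis-fused cyclohexene δ-lactone with dioxolane (key-step product) | CC3(OCCO3)[C@H]1C=C[C@@H]2[C@H](C1)C(=O)OC[C@]21C(=O)C[C@H]2OC[C@@H]1C2(C)C | intermediate
22 | saturated ketal lactone | CC3(OCCO3)[C@H]1CC[C@@H]2[C@H](C1)C(=O)OC[C@]21C(=O)C[C@H]2OC[C@@H]1C2(C)C | intermediate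
23 | axial (7'S) methyl ketone | CC(=O)[C@H]1CC[C@@H]2[C@H](C1)C(=O)OC[C@]21C(=O)C[C@H]2OC[C@@H]1C2(C)C | intermediate
24 | equatorial (7'R) methyl ketone | CC(=O)[C@@H]1CC[C@@H]2[C@H](C1)C(=O)OC[C@]21C(=O)C[C@H]2OC[C@@H]1C2(C)C | intermediate
25 | isopropenyl compound | C=C(C)[C@@H]1CC[C@@H]2[C@H](C1)C(=O)OC[C@]21C(=O)C[C@H]2OC[C@@H]1C2(C)C | intermediate
26 | 2-substituted allyl alcohol | C=C(CO)[C@@H]1CC[C@@H]2[C@H](C1)C(=O)OC[C@]21C(=O)C[C@H]2OC[C@@H]1C2(C)C | intermediate
27 | 2-substituted acrylaldehyde | C=C(C=O)[C@@H]1CC[C@@H]2[C@H](C1)C(=O)OC[C@]21C(=O)C[C@H]2OC[C@@H]1C2(C)C | intermediate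
28 | CNP0268721.2 | C=C(C(=O)O)[C@@H]1CC[C@@H]2[C@H](C1)C(=O)OC[C@]21C(=O)C[C@H]2OC[C@@H]1C2(C)C | target

## Step count

- Total steps: 19.
- Longest linear sequence: 17 (steps 1–4 and 7–19, from 1).

## Steps most likely to fail

**Step 14.**
- What may go wrong: slow cycloaddition because the ester resists its s-cis form, leakage into the exo mode, or polymerisation of the acrylate on long heating.
- Fallback, from 18 back to 22: the dienophile is changed to an alkyne, which removes the endo/exo question. Compound 18 is esterified with propiolic acid (DCC, CH2Cl2, −20 °C) to the propiolate ester F1. Its linear, more reactive dienophile should cyclise in toluene at about 110 °C, through the same rotamer about C2–Ca, to the cyclohexa-1,4-diene lactone F2. Hydrogenation (H2, Pd/C, EtOAc) of both ring alkenes from the face opposite to C2 and the dioxolanyl carbon should set C8a' and give 22.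

**Step 10.**
- What may go wrong: loss of material through intermolecular acyl transfer, O-acylation, or opening of the dioxolane by β-elimination from the extended enolate.
- Fallback, from 13 back to 18: the bridge is closed first and the one-carbon unit is brought in as formaldehyde. Catalytic DBU in CH2Cl2 closes 13 to the 2-alkylidene oxabicyclic ketone F3. KN(SiMe3)2 (THF, −78 °C) then removes the exposed side-chain proton next to the dioxolane, and monomeric formaldehyde is added at −78 °C with an acetic acid quench. The aldol addition at C2 should come from the face of the O6–C7 bridge, because the other face is covered by the syn methyl group on C8. This gives 18 directly and makes steps 10 to 12 unnecessary.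

**Step 2.**
- What may go wrong: slow insertion at the neopentyl β-carbon, so that protodeboronation of the vinyl donor, a second addition, or eroded enantioselectivity take over.
- Fallback, from 2 back to 5: a silicon-masked hydroxymethyl nucleophile replaces vinyl. (Isopropoxydimethylsilyl)methylmagnesium chloride is added under CuBr·SMe2 and a Josiphos-type ferrocenyl diphosphine of the appropriate hand (t-BuOMe, −75 °C) to give the silane F4. Tamao–Kumada oxidation (H2O2, KF, KHCO3, THF/MeOH) then turns C–Si into C–OH and gives 5 without ozonolysis.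

## Further compounds

F1 | step 14 | [(1R,2S,5R)-8,8-dimethyl-2-[(1E,3E)-4-(2-methyl-1,3-dioxolan-2-yl)buta-1,3-dien-1-yl]-3-oxo-6-oxabicyclo[3.2.1]octan-2-yl]methyl propiolate | C#CC(=O)OC[C@@]1(/C=C/C=C/C2(C)OCCO2)C(=O)C[C@H]2OC[C@@H]1C2(C)C
F2 | step 14 | cyclohexa-1,4-diene δ-lactone (C8'=C8a' conjugated with the lactone, C5'=C6' isolated, C2 and dioxolanyl carbon cis) | CC3(OCCO3)[C@H]1C=C[C@@H]2C(=C1)C(=O)OC[C@]21C(=O)C[C@H]2OC[C@@H]1C2(C)C
F3 | step 10 | (1R,2E,5R)-8,8-dimethyl-2-[(E)-4-(2-methyl-1,3-dioxolan-2-yl)but-2-en-1-ylidene]-6-oxabicyclo[3.2.1]octan-3-one | O=C1C[C@H]2OC[C@H](C2(C)C)/C1=C\C=C\CC3(C)OCCO3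
F4 | step 2 | (S)-5-{[isopropoxy(dimethyl)silyl]methyl}-4,4-dimethylcyclohex-2-en-1-one | CC(C)O[Si](C)(C)C[C@H]1CC(=O)C=CC1(C)C
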